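**Retrosynthetic overview**
- The ring is numbered C1 (C=O), C2 (C–CH3), C3 (C–CH2COPr), C4 (CH2), C5 (CHOH), C6 (C(CH3)–O-orsellinoyl). The strategy rests on quaternary C6 lying between the C1 carbonyl and the C5 carbinol of the single carbocycle, so C5 and C6 both come from a mirror-symmetric 2-aroyloxy-2-methylcyclohexane-1,3-dione whose two carbonyls are enantiotopic.
- Late disconnections: the three O–Si bonds (global desilylation), C2=C3 (Saegusa–Ito), C3–CH2 (Mukaiyama–Michael addition of the pentan-2-one enol silane), then C2=C3 and C2–CH3 (dehydrogenation, enolate methylation; C2 is the only enolisable position).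
- Key disconnection: the C5–H bond, made by ketoreductase mono-reduction of one enantiotopic carbonyl of the dione ester.
- The C6–O bond comes from oxidative coupling on trivalent iodine (PhIO) of one molecule of 2-methylcyclohexane-1,3-dione with one molecule of bis-silylated orsellinic acid.
- No ring is formed: the carbocycle is bought as 2-methylcyclohexane-1,3-dione and the arene as orsellinic acid.

Key step: step 3

Remark: TBS = tert-butyldimethylsilyl, TMS = trimethylsilyl. C2 in compound 10 and C3 in compound 16 are transient stereocentres expected as epimer mixtures; both are erased on dehydrogenation. A ketoreductase with the required selectivity is assumed to be found by screening a commercial panel.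

**Step 1**
Reactants: 1 orsellinic acid (2,4-dihydroxy-6-methylbenzoic acid)
Product: 3 2,4-bis[(tert-butyldimethylsilyl)oxy]-6-methylbenzoic acid, via tris-silyl ester 2 (not isolated)
Conditions: TBSCl, imidazole, DMF, rt → 40 °C; then AcOH, THF/H2O, rt
Reagents that add atoms: tert-butyldimethylsilyl chloride, CC(C)(C)[Si](C)(C)Cl
Why: Imidazole-promoted silylation should cap both phenols and the carboxyl group, and the silyl ester, far more labile than the aryl silyl ethers, is then hydrolysed selectively by aqueous AcOH (chemoselective silyl ester cleavage).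

**Step 2**
Reactants: 3 2,4-bis[(tert-butyldimethylsilyl)oxy]-6-methylbenzoic acid; 4 2-methylcyclohexane-1,3-dione
Product: 6 2-methyl-1,3-dioxocyclohexan-2-yl 2,4-bis[(tert-butyldimethylsilyl)oxy]-6-methylbenzoate, via iodanyl enol ether 5 (not isolated)
Conditions: PhIO (1.3 equiv), 3 (1.5 equiv, surplus recovered), 4 Å molecular sieves, MeCN/CH2Cl2, 0 °C → rt
Reagents that add atoms: none
Why: Trivalent-iodine-mediated α-acyloxylation of a 1,3-dicarbonyl compound with a carboxylic acid: acid 3 depolymerises PhIO to an aroyloxy-λ3-iodane, the enol oxygen of 4 exchanges onto iodine to give 5, and the aroyloxy group is then delivered through oxygen to the central carbon with reductive loss of PhI, a carboxylate O-attack that the two ortho substituents of the arene do not impede, so the quaternary C–O bond forms without a hindered esterification; 6 keeps a mirror plane, so no stereochemical issue arises.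

**Step 3**
Reactants: 6 2-methyl-1,3-dioxocyclohexan-2-yl 2,4-bis[(tert-butyldimethylsilyl)oxy]-6-methylbenzoate
Product: 7 (1R,6S)-6-hydroxy-1-methyl-2-oxocyclohexyl 2,4-bis[(tert-butyldimethylsilyl)oxy]-6-methylbenzoate (OH trans to the aroyloxy group)
Conditions: ketoreductase (NADPH-dependent, panel-selected), NADP+ (cat.), D-glucose, glucose dehydrogenase, KH2PO4/K2HPO4 buffer pH 7.0, DMSO (10% v/v), 30 °C
Reagents that add atoms: none
Why: In the active site NADPH transfers hydride to the Re face of the pro-S carbonyl of 6 while the active-site acid protonates the oxygen, and glucose dehydrogenase returns NADP+ to NADPH at the expense of glucose, which makes the reduction effectively irreversible. The closest known reaction type is the ketoreductase (or yeast) desymmetrising mono-reduction of 2,2-disubstituted cycloalkane-1,3-diones. No ring closes and no skeletal bond forms; only the C5–H bond is made. C5 (S) is fixed by the face of hydride delivery, which the enzyme pocket dictates, and C6 (R) becomes stereogenic in the same event because the enzyme distinguishes the two enantiotopic carbonyls. The step needs enantiotopic-group selection together with hydride delivery syn to the aroyloxy group (anti to the methyl group), and the substrate helps by presenting a strongly differentiated large (aroyloxy) and small (methyl) pair on prochiral C6 flanked by two otherwise identical ring arms. Mono-reduction should hold because hydroxy ketone 7 is a more hindered and poorer substrate than the dione, and pH 7 avoids retro-aldol opening and acyl migration.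

**Step 4**
Reactants: 7 (1R,6S)-6-hydroxy-1-methyl-2-oxocyclohexyl 2,4-bis[(tert-butyldimethylsilyl)oxy]-6-methylbenzoate
Product: 8 (1R,6S)-6-[(tert-butyldimethylsilyl)oxy]-1-methyl-2-oxocyclohexyl 2,4-bis[(tert-butyldimethylsilyl)oxy]-6-methylbenzoate
Conditions: TBSOTf, 2,6-lutidine, CH2Cl2, −78 → 0 °C
Reagents that add atoms: tert-butyldimethylsilyl trifluoromethanesulfonate, CC(C)(C)[Si](C)(C)OS(=O)(=O)C(F)(F)F
Why: Silyl triflate silylation with a hindered pyridine base should protect the neopentyl-type secondary alcohol at low temperature without forming the alkoxide that could trigger retro-aldol opening or 1,2-acyl migration; the stereocentres are untouched.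

**Step 5**
Reactants: 8 (1R,6S)-6-[(tert-butyldimethylsilyl)oxy]-1-methyl-2-oxocyclohexyl 2,4-bis[(tert-butyldimethylsilyl)oxy]-6-methylbenzoate
Product: 10 (1R,6S)-6-[(tert-butyldimethylsilyl)oxy]-1,3-dimethyl-2-oxocyclohexyl 2,4-bis[(tert-butyldimethylsilyl)oxy]-6-methylbenzoate (mixture of epimers at the new CH–CH3 carbon), via lithium enolate 9 (not isolated)
Conditions: LiN(SiMe3)2, THF, −78 °C; then MeI, DMPU, −78 → −30 °C
Reagents that add atoms: iodomethane, CI
Why: Kinetic enolate alkylation: C6 is quaternary, so LiN(SiMe3)2 can enolise only toward C2, and this base is too weak to metalate the benzylic methyl group of the toluate-type ester and too hindered to attack the ester carbonyl; the C2 epimer mixture is inconsequential because C2 becomes sp2 in step 6.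

**Step 6**
Reactants: 10 (1R,6S)-6-[(tert-butyldimethylsilyl)oxy]-1,3-dimethyl-2-oxocyclohexyl 2,4-bis[(tert-butyldimethylsilyl)oxy]-6-methylbenzoate
Product: 11 (1R,6S)-6-[(tert-butyldimethylsilyl)oxy]-1,3-dimethyl-2-[(trimethylsilyl)oxy]cyclohex-2-en-1-yl 2,4-bis[(tert-butyldimethylsilyl)oxy]-6-methylbenzoate
Conditions: TMSOTf, Et3N, CH2Cl2, 0 °C → rt
Reagents that add atoms: trimethylsilyl trifluoromethanesulfonate, C[Si](C)(C)OS(=O)(=O)C(F)(F)F
Why: Soft enolisation (carbonyl activation by TMSOTf, removal of the C2–H by Et3N) can give only the C1–C2 enol silane, which fixes the site of the dehydrogenation.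

**Step 7**
Reactants: 11 (1R,6S)-6-[(tert-butyldimethylsilyl)oxy]-1,3-dimethyl-2-[(trimethylsilyl)oxy]cyclohex-2-en-1-yl 2,4-bis[(tert-butyldimethylsilyl)oxy]-6-methylbenzoate
Product: 12 (1R,6S)-6-[(tert-butyldimethylsilyl)oxy]-1,3-dimethyl-2-oxocyclohex-3-en-1-yl 2,4-bis[(tert-butyldimethylsilyl)oxy]-6-methylbenzoate
Conditions: Pd(OAc)2 (1.1 equiv), MeCN, rt
Reagents that add atoms: none
Why: Saegusa–Ito oxidation: transmetalation gives the palladium enolate, and syn β-hydride elimination of a ring C3–H should deliver the conjugated endocyclic 2-methyl enone in preference to the exocyclic methylene isomer.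

**Step 8**
Reactants: 13 pentan-2-one
Product: 15 trimethyl(pent-1-en-2-yloxy)silane, via lithium enolate 14 (not isolated)
Conditions: LiN(iPr)2, THF, −78 °C; then TMSCl, −78 °C → rt; distillation
Reagents that add atoms: chlorotrimethylsilane, C[Si](C)(C)Cl
Why: Kinetic deprotonation of the methyl ketone at its less hindered CH3 group at −78 °C followed by O-silylation should give mainly the terminal enol silane (kinetic enol silane formation), and any internal isomer is the slower donor in step 9.

**Step 9**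
Reactants: 12 (1R,6S)-6-[(tert-butyldimethylsilyl)oxy]-1,3-dimethyl-2-oxocyclohex-3-en-1-yl 2,4-bis[(tert-butyldimethylsilyl)oxy]-6-methylbenzoate; 15 trimethyl(pent-1-en-2-yloxy)silane
Product: 16 (1R,6S)-6-[(tert-butyldimethylsilyl)oxy]-1,3-dimethyl-4-(2-oxopentyl)-2-[(trimethylsilyl)oxy]cyclohex-2-en-1-yl 2,4-bis[(tert-butyldimethylsilyl)oxy]-6-methylbenzoate (mixture of epimers at the side-chain-bearing carbon)
Conditions: HNTf2 (3 mol%), CH2Cl2, −78 °C; then Et3N
Reagents that add atoms: none
Why: Mukaiyama–Michael addition: Me3SiNTf2 formed in situ from HNTf2 and 15 silylates the enone oxygen, the terminal enol silane adds at the unhindered C3 (1,2-addition is blocked by quaternary C6 next to the carbonyl), and desilylation of the resulting side-chain oxocarbenium ion regenerates the silyl Lewis acid, leaving the ring as the C1–C2 enol silane; the C3 configuration is irrelevant.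

**Step 10**
Reactants: 16 (1R,6S)-6-[(tert-butyldimethylsilyl)oxy]-1,3-dimethyl-4-(2-oxopentyl)-2-[(trimethylsilyl)oxy]cyclohex-2-en-1-yl 2,4-bis[(tert-butyldimethylsilyl)oxy]-6-methylbenzoate
Product: 17 (1R,6S)-6-[(tert-butyldimethylsilyl)oxy]-1,3-dimethyl-2-oxo-4-(2-oxopentyl)cyclohex-3-en-1-yl 2,4-bis[(tert-butyldimethylsilyl)oxy]-6-methylbenzoate
Conditions: Pd(OAc)2 (1.2 equiv), MeCN, rt → 40 °C
Reagents that add atoms: none
Why: Saegusa–Ito oxidation of the regiodefined enol silane: palladation at C2 and syn β-hydride elimination of the tertiary C3–H should restore C2=C3 as the tetrasubstituted enone and erase the C3 stereocentre, while the side-chain ketone, never present as an enol silane, stays untouched.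

**Step 11**
Reactants: 17 (1R,6S)-6-[(tert-butyldimethylsilyl)oxy]-1,3-dimethyl-2-oxo-4-(2-oxopentyl)cyclohex-3-en-1-yl 2,4-bis[(tert-butyldimethylsilyl)oxy]-6-methylbenzoate
Product: 18 talarophilone, (1R,6S)-6-hydroxy-1,3-dimethyl-2-oxo-4-(2-oxopentyl)cyclohex-3-en-1-yl 2,4-dihydroxy-6-methylbenzoate
Conditions: HF·pyridine, pyridine, THF, 0 °C → rt
Reagents that add atoms: none
Why: Fluoride-driven Si–O cleavage removes the two aryl and the one alkyl silyl ether in one operation under weakly acidic, buffered conditions, which should avoid base-induced acyl migration to the C5 hydroxyl, enolisation of the doubly activated side-chain CH2 and vinylogous elimination of the C5 hydroxyl; C5 and C6 are not touched.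

**Compound list**
1 | orsellinic acid (2,4-dihydroxy-6-methylbenzoic acid) | Cc1cc(O)cc(O)c1C(=O)O | starting material
2 | tert-butyldimethylsilyl 2,4-bis[(tert-butyldimethylsilyl)oxy]-6-methylbenzoate | Cc1cc(O[Si](C)(C)C(C)(C)C)cc(O[Si](C)(C)C(C)(C)C)c1C(=O)O[Si](C)(C)C(C)(C)C | intermediate
3 | 2,4-bis[(tert-butyldimethylsilyl)oxy]-6-methylbenzoic acid | Cc1cc(O[Si](C)(C)C(C)(C)C)cc(O[Si](C)(C)C(C)(C)C)c1C(=O)O | intermediate
4 | 2-methylcyclohexane-1,3-dione | CC1C(=O)CCCC1=O | starting material
5 | ({2,4-bis[(tert-butyldimethylsilyl)oxy]-6-methylbenzoyl}oxy)[(2-methyl-3-oxocyclohex-1-en-1-yl)oxy](phenyl)-λ3-iodane (iodanyl enol ether of 4) | CC1=C(OI(OC(=O)c2c(C)cc(O[Si](C)(C)C(C)(C)C)cc2O[Si](C)(C)C(C)(C)C)c2ccccc2)CCCC1=O | intermediate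
6 | 2-methyl-1,3-dioxocyclohexan-2-yl 2,4-bis[(tert-butyldimethylsilyl)oxy]-6-methylbenzoate (achiral) | CC1(OC(=O)c2c(C)cc(O[Si](C)(C)C(C)(C)C)cc2O[Si](C)(C)C(C)(C)C)C(=O)CCCC1=O | intermediate
7 | (1R,6S)-6-hydroxy-1-methyl-2-oxocyclohexyl 2,4-bis[(tert-butyldimethylsilyl)oxy]-6-methylbenzoate | O=C1CCC[C@H](O)[C@@]1(C)OC(=O)c1c(C)cc(O[Si](C)(C)C(C)(C)C)cc1O[Si](C)(C)C(C)(C)C | intermediate
8 | (1R,6S)-6-[(tert-butyldimethylsilyl)oxy]-1-methyl-2-oxocyclohexyl 2,4-bis[(tert-butyldimethylsilyl)oxy]-6-methylbenzoate | O=C1CCC[C@H](O[Si](C)(C)C(C)(C)C)[C@@]1(C)OC(=O)c1c(C)cc(O[Si](C)(C)C(C)(C)C)cc1O[Si](C)(C)C(C)(C)C | intermediate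
9 | lithium (5S,6R)-6-({2,4-bis[(tert-butyldimethylsilyl)oxy]-6-methylbenzoyl}oxy)-5-[(tert-butyldimethylsilyl)oxy]-6-methylcyclohex-1-en-1-olate (lithium enolate of 8) | [Li+].[O-]C1=CCC[C@H](O[Si](C)(C)C(C)(C)C)[C@@]1(C)OC(=O)c1c(C)cc(O[Si](C)(C)C(C)(C)C)cc1O[Si](C)(C)C(C)(C)C | intermediate
10 | (1R,6S)-6-[(tert-butyldimethylsilyl)oxy]-1,3-dimethyl-2-oxocyclohexyl 2,4-bis[(tert-butyldimethylsilyl)oxy]-6-methylbenzoate (C3 epimers) | O=C1C(C)CC[C@H](O[Si](C)(C)C(C)(C)C)[C@@]1(C)OC(=O)c1c(C)cc(O[Si](C)(C)C(C)(C)C)cc1O[Si](C)(C)C(C)(C)C | intermediate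
11 | (1R,6S)-6-[(tert-butyldimethylsilyl)oxy]-1,3-dimethyl-2-[(trimethylsilyl)oxy]cyclohex-2-en-1-yl 2,4-bis[(tert-butyldimethylsilyl)oxy]-6-methylbenzoate | C[Si](C)(C)OC1=C(C)CC[C@H](O[Si](C)(C)C(C)(C)C)[C@@]1(C)OC(=O)c1c(C)cc(O[Si](C)(C)C(C)(C)C)cc1O[Si](C)(C)C(C)(C)C | intermediate
12 | (1R,6S)-6-[(tert-butyldimethylsilyl)oxy]-1,3-dimethyl-2-oxocyclohex-3-en-1-yl 2,4-bis[(tert-butyldimethylsilyl)oxy]-6-methylbenzoate | O=C1C(C)=CC[C@H](O[Si](C)(C)C(C)(C)C)[C@@]1(C)OC(=O)c1c(C)cc(O[Si](C)(C)C(C)(C)C)cc1O[Si](C)(C)C(C)(C)C | intermediate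
13 | pentan-2-one | CCCC(C)=O | starting material
14 | lithium pent-1-en-2-olate | [Li+].[O-]C(=C)CCC | intermediate
15 | trimethyl(pent-1-en-2-yloxy)silane | C=C(CCC)O[Si](C)(C)C | intermediate
16 | (1R,6S)-6-[(tert-butyldimethylsilyl)oxy]-1,3-dimethyl-4-(2-oxopentyl)-2-[(trimethylsilyl)oxy]cyclohex-2-en-1-yl 2,4-bis[(tert-butyldimethylsilyl)oxy]-6-methylbenzoate (C4 epimers) | CCCC(=O)CC1C(C)=C(O[Si](C)(C)C)[C@](C)(OC(=O)c2c(C)cc(O[Si](C)(C)C(C)(C)C)cc2O[Si](C)(C)C(C)(C)C)[C@@H](O[Si](C)(C)C(C)(C)C)C1 | intermediate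
17 | (1R,6S)-6-[(tert-butyldimethylsilyl)oxy]-1,3-dimethyl-2-oxo-4-(2-oxopentyl)cyclohex-3-en-1-yl 2,4-bis[(tert-butyldimethylsilyl)oxy]-6-methylbenzoate | CCCC(=O)CC1=C(C)C(=O)[C@](C)(OC(=O)c2c(C)cc(O[Si](C)(C)C(C)(C)C)cc2O[Si](C)(C)C(C)(C)C)[C@@H](O[Si](C)(C)C(C)(C)C)C1 | intermediate
18 | talarophilone, (1R,6S)-6-hydroxy-1,3-dimethyl-2-oxo-4-(2-oxopentyl)cyclohex-3-en-1-yl 2,4-dihydroxy-6-methylbenzoate | CCCC(=O)CC1=C(C)C(=O)[C@](C)(OC(=O)c2c(C)cc(O)cc2O)[C@@H](O)C1 | target

**Step count**
Total steps: 11. Longest linear sequence: 10 steps (steps 1–7 and 9–11, from orsellinic acid); step 8 is a one-step side branch.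

**Steps most likely to fail**

1. Step 3. The bulky, lipophilic bis-silylated substrate may be poorly accepted by the enzyme, hydride may be delivered anti to the aroyloxy group, or the wrong enantiotopic carbonyl may be chosen. Fallback: the desymmetrisation would be run as a Noyori–Ikariya asymmetric transfer hydrogenation, setting out from 6 with RuCl[(S,S)-TsDPEN](p-cymene) (or its antipode, chosen by screening) in HCO2H/Et3N at rt. Selectivity then comes from a small-molecule bifunctional catalyst in an organic medium in which 6 dissolves freely. The fallback returns to the route at 7, and no new compound arises (F0).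

2. Step 9. Conjugate addition to the hindered α-methyl enone may be sluggish, or the silyl group may be lost or scrambled, which would leave a 1,5-diketone that cannot be re-enolised regioselectively. Fallback, setting out from 12 and returning at 17: the side chain would be introduced as a masked ketone by Hosomi–Sakurai allylation. The allylsilane trimethyl(2-methylidenepentyl)silane F1 would be made by NiCl2(dppp)-catalysed Kumada coupling of 2-bromopent-1-ene with Me3SiCH2MgCl. F1 would be added to 12 with TiCl4 in CH2Cl2 at −78 °C to give (1R,6S)-6-[(tert-butyldimethylsilyl)oxy]-1,3-dimethyl-4-(2-methylidenepentyl)-2-oxocyclohexyl 2,4-bis[(tert-butyldimethylsilyl)oxy]-6-methylbenzoate F2. Soft enolisation (TMSOTf, Et3N), possible only toward C2, would then give (1R,6S)-6-[(tert-butyldimethylsilyl)oxy]-1,3-dimethyl-4-(2-methylidenepentyl)-2-[(trimethylsilyl)oxy]cyclohex-2-en-1-yl 2,4-bis[(tert-butyldimethylsilyl)oxy]-6-methylbenzoate F3. Pd(OAc)2 in MeCN would convert it into (1R,6S)-6-[(tert-butyldimethylsilyl)oxy]-1,3-dimethyl-4-(2-methylidenepentyl)-2-oxocyclohex-3-en-1-yl 2,4-bis[(tert-butyldimethylsilyl)oxy]-6-methylbenzoate F4. Ozonolysis of the electron-rich 1,1-disubstituted alkene (O3, pyridine, CH2Cl2, −78 °C; then Me2S) should outpace attack on the electron-poor tetrasubstituted enone and give 17.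

3. Step 2. Transfer of a hydroxy instead of the aroyloxy ligand from iodine, oxidation of the electron-rich arene by the iodane, or slow delivery of the carboxylate to the tertiary carbon may erode the coupling. Fallback, setting out from 3 and 4 and returning at 6: the aroyloxy group would be delivered from a peroxide O–O bond instead of from trivalent iodine. Acid 3 would be coupled with 30% aq. H2O2 by DCC (DMAP cat., CH2Cl2, −10 → 0 °C) to give bis{2,4-bis[(tert-butyldimethylsilyl)oxy]-6-methylbenzoyl} peroxide F5. Dione 4 would be deprotonated with NaH in THF/DMF at 0 °C to sodium 2-methyl-3-oxocyclohex-1-en-1-olate F6. The central carbon of F6 should attack a peroxide oxygen of F5 with loss of the aroylate (electrophilic α-aroyloxylation of a 1,3-dicarbonyl enolate), the ortho substituents shielding the peroxide carbonyls from O-acylation, to give 6.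

**Further compounds**
F0 | step 3 | none | none
F1 | step 9 | trimethyl(2-methylidenepentyl)silane | C=C(CCC)C[Si](C)(C)C
F2 | step 9 | (1R,6S)-6-[(tert-butyldimethylsilyl)oxy]-1,3-dimethyl-4-(2-methylidenepentyl)-2-oxocyclohexyl 2,4-bis[(tert-butyldimethylsilyl)oxy]-6-methylbenzoate (C3/C4 epimers) | CCCC(=C)CC1C(C)C(=O)[C@](C)(OC(=O)c2c(C)cc(O[Si](C)(C)C(C)(C)C)cc2O[Si](C)(C)C(C)(C)C)[C@@H](O[Si](C)(C)C(C)(C)C)C1
F3 | step 9 | (1R,6S)-6-[(tert-butyldimethylsilyl)oxy]-1,3-dimethyl-4-(2-methylidenepentyl)-2-[(trimethylsilyl)oxy]cyclohex-2-en-1-yl 2,4-bis[(tert-butyldimethylsilyl)oxy]-6-methylbenzoate (C4 epimers) | CCCC(=C)CC1C(C)=C(O[Si](C)(C)C)[C@](C)(OC(=O)c2c(C)cc(O[Si](C)(C)C(C)(C)C)cc2O[Si](C)(C)C(C)(C)C)[C@@H](O[Si](C)(C)C(C)(C)C)C1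
F4 | step 9 | (1R,6S)-6-[(tert-butyldimethylsilyl)oxy]-1,3-dimethyl-4-(2-methylidenepentyl)-2-oxocyclohex-3-en-1-yl 2,4-bis[(tert-butyldimethylsilyl)oxy]-6-methylbenzoate | CCCC(=C)CC1=C(C)C(=O)[C@](C)(OC(=O)c2c(C)cc(O[Si](C)(C)C(C)(C)C)cc2O[Si](C)(C)C(C)(C)C)[C@@H](O[Si](C)(C)C(C)(C)C)C1
F5 | step 2 | bis{2,4-bis[(tert-butyldimethylsilyl)oxy]-6-methylbenzoyl} peroxide | Cc1cc(O[Si](C)(C)C(C)(C)C)cc(O[Si](C)(C)C(C)(C)C)c1C(=O)OOC(=O)c1c(C)cc(O[Si](C)(C)C(C)(C)C)cc1O[Si](C)(C)C(C)(C)C
F6 | step 2 | sodium 2-methyl-3-oxocyclohex-1-en-1-olate | CC1=C([O-])CCCC1=O.[Na+]
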